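**Retrosynthetic overview**
1. Licoleafol ⇐ buffered desilylation ⇐ E-selective allylic hydroxylation of the 8-prenyl group of a B-ring-silylated (2S)-8-prenyl-5,7-dihydroxyflavanone.
2. That flavanone ⇐ one flask, two rings: an acyclic δ-hydroxy-β-diketone carrying a dioxinone closes ring C (O1–C8a, cyclodehydration), then ring A (C4a–C5, acylketene 6π closure); ring B is bought.
3. Acyclic precursor ⇐ C4–C4a Claisen coupling of an (S)-β-hydroxy thioester (C2–C4) with the dianion of a prenylated keto-dioxinone (C4a, C8a, C8, C7, C6, C5).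
4. (S)-β-Hydroxy thioester ⇐ catalytic asymmetric Mukaiyama aldol on silylated 3,4-dihydroxybenzaldehyde; keto-dioxinone ⇐ 2,2,6-trimethyl-1,3-dioxin-4-one + acetyl chloride + prenyl bromide.
5. C2 is set once (aldol) and carried with retention; the C8 position of the side chain is fixed before any ring exists.

Assumption: ketene silyl thioacetal 3 is bought (otherwise one flask from S-tert-butyl thioacetate, LDA, TMSCl); atom labels C2–C8a are those of the final chromanone.

**Step 1**
Reactants: 1 3,4-dihydroxybenzaldehyde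
Product: 2 3,4-bis(triisopropylsilyloxy)benzaldehyde
Conditions: TIPSCl (2.3 equiv), imidazole (5 equiv), DMF, 0 °C → rt
Reagents that add atoms: chlorotriisopropylsilane, CC(C)[Si](Cl)(C(C)C)C(C)C
Why: Imidazole-promoted O-silylation (silyl ether protection) of both phenols; aryl TIPS ethers tolerate Ti(IV), lithium amides and 110 °C and are removed last with buffered fluoride.

**Step 2**
Reactants: 2 3,4-bis(triisopropylsilyloxy)benzaldehyde; 3 1-(tert-butylsulfanyl)-1-(trimethylsilyloxy)ethene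
Product: 4 S-tert-butyl (3S)-3-[3,4-bis(triisopropylsilyloxy)phenyl]-3-hydroxypropanethioate
Conditions: Ti(OiPr)4 (10–20 mol%), (S)-BINOL (10–20 mol%), 4 Å MS, Et2O, −20 °C; then 1 M HCl, THF, 0 °C
Reagents that add atoms: none
Why: Catalytic asymmetric Mukaiyama aldol addition in which the BINOL–Ti(IV) Lewis acid with the (S) ligand directs the ketene acetal to the Si face of the aldehyde, giving the S carbinol (future C2, the only stereocentre); the sense is confirmed by Mosher analysis and the (R) ligand is used if it is reversed.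

**Step 3**
Reactants: 5 2,2,6-trimethyl-4H-1,3-dioxin-4-one; 6 acetyl chloride; 7 1-bromo-3-methylbut-2-ene
Product: 9 2,2-dimethyl-6-(6-methyl-2-oxohept-5-en-3-yl)-4H-1,3-dioxin-4-one, via keto-dioxinone 8 (not isolated)
Conditions: 5 (2.0 equiv), LiHMDS (2.0 equiv), THF, −78 °C; AcCl (1.0 equiv); then prenyl bromide (1.0 equiv), DMPU, −78 °C → rt
Reagents that add atoms: none
Why: Vinylogous Claisen-type γ-C-acylation of the lithium dienolate, whose second equivalent deprotonates the more acidic product 8, and SN2 C-alkylation of that enolate in the same flask at the doubly activated carbon; this puts the C5 chain on the future C8 before any ring exists (the new methine centre is racemic and is lost in step 5).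

**Step 4**
Reactants: 4 S-tert-butyl (3S)-3-[3,4-bis(triisopropylsilyloxy)phenyl]-3-hydroxypropanethioate; 9 2,2-dimethyl-6-(6-methyl-2-oxohept-5-en-3-yl)-4H-1,3-dioxin-4-one
Product: 10 6-[(10S)-10-[3,4-bis(triisopropylsilyloxy)phenyl]-10-hydroxy-2-methyl-6,8-dioxodec-2-en-5-yl]-2,2-dimethyl-4H-1,3-dioxin-4-one
Conditions: 9 (2.2 equiv), LDA (4.4 equiv), THF, −78 °C; add lithium alkoxide of 4 (LiHMDS, 1.0 equiv), −78 → −40 °C; AcOH, −78 °C
Reagents that add atoms: none
Why: Claisen condensation of a 1,3-dianion (Hauser-type terminal carbanion of the β-dicarbonyl dianion) with the thioester forms the C4–C4a bond; the carbinol is carried as its lithium alkoxide and its configuration is untouched (10 is a mixture of epimers at the dioxinone-bearing carbon and of enol tautomers).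

**Step 5**
Reactants: 10 6-[(10S)-10-[3,4-bis(triisopropylsilyloxy)phenyl]-10-hydroxy-2-methyl-6,8-dioxodec-2-en-5-yl]-2,2-dimethyl-4H-1,3-dioxin-4-one
Product: 13 (2S)-2-[3,4-bis(triisopropylsilyloxy)phenyl]-5,7-dihydroxy-8-(3-methylbut-2-en-1-yl)-2,3-dihydro-4H-chromen-4-one, via dihydropyranone 11 (not isolated), via acylketene 12 (not isolated)
Conditions: PPTS (10 mol%), 4 Å MS, PhMe (0.01 M), 50 °C until 10 is consumed; then 110 °C, same flask
Reagents that add atoms: none
Why: Proposed new method: PPTS first closes ring C by the standard cyclodehydration of a δ-hydroxy-β-diketone to a 2,3-dihydro-4H-pyran-4-one (hemiketal at C8a, loss of water; the C2–O bond is never broken, so S is retained and O1 ends up next to the prenyl-bearing carbon), then at 110 °C the dioxinone loses acetone by retro-hetero-Diels–Alder to acylketene 12, whose enol is a dienylketene (C5=C6, C7=C8, C8a=C4a) that closes ring A by 6π-electrocyclisation (equivalently C-acylation of the enol-ether carbon C4a) and tautomerises to the phloroglucinol ring; the closest known reactions are thermal dioxinone-to-acylketene aromatisation cascades and the dienylketene electrocyclisation that ends the Danheiser benzannulation, and O-trapping to a pyrone is disfavoured because the only oxygen within six-ring reach is the ring ether.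

**Step 6**
Reactants: 13 (2S)-2-[3,4-bis(triisopropylsilyloxy)phenyl]-5,7-dihydroxy-8-(3-methylbut-2-en-1-yl)-2,3-dihydro-4H-chromen-4-one
Product: 14 (2S)-2-[3,4-bis(triisopropylsilyloxy)phenyl]-5,7-dihydroxy-8-[(2E)-4-hydroxy-3-methylbut-2-en-1-yl]-2,3-dihydro-4H-chromen-4-one
Conditions: SeO2 (0.5 equiv), t-BuOOH (3 equiv, decane), salicylic acid (10 mol%), CH2Cl2, 0 °C → rt
Reagents that add atoms: tert-butyl hydroperoxide, CC(C)(C)OO (oxygen relayed through catalytic selenium dioxide, O=[Se]=O)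
Why: SeO2/t-BuOOH allylic oxidation (ene reaction, then [2,3]-sigmatropic shift) attacks the trisubstituted alkene at the methyl trans to the chain and gives the E allylic alcohol; C2 is not affected under these neutral conditions.

**Step 7**
Reactants: 14 (2S)-2-[3,4-bis(triisopropylsilyloxy)phenyl]-5,7-dihydroxy-8-[(2E)-4-hydroxy-3-methylbut-2-en-1-yl]-2,3-dihydro-4H-chromen-4-one
Product: 15 licoleafol, (2S)-2-(3,4-dihydroxyphenyl)-5,7-dihydroxy-8-[(2E)-4-hydroxy-3-methylbut-2-en-1-yl]-2,3-dihydro-4H-chromen-4-one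
Conditions: TBAF (2.4 equiv), AcOH (2.6 equiv), THF, 0 °C
Reagents that add atoms: none
Why: Fluoride desilylation of the two aryl silyl ethers, buffered with acetic acid so that no phenoxide-driven ring opening (retro-oxa-Michael) can racemise C2.

**Compound list**
1 | 3,4-dihydroxybenzaldehyde | O=Cc1ccc(O)c(O)c1 | starting material
2 | 3,4-bis(triisopropylsilyloxy)benzaldehyde | O=Cc1ccc(O[Si](C(C)C)(C(C)C)C(C)C)c(O[Si](C(C)C)(C(C)C)C(C)C)c1 | intermediate
3 | 1-(tert-butylsulfanyl)-1-(trimethylsilyloxy)ethene | C=C(O[Si](C)(C)C)SC(C)(C)C | starting material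
4 | S-tert-butyl (3S)-3-[3,4-bis(triisopropylsilyloxy)phenyl]-3-hydroxypropanethioate | O[C@H](c1ccc(O[Si](C(C)C)(C(C)C)C(C)C)c(O[Si](C(C)C)(C(C)C)C(C)C)c1)CC(=O)SC(C)(C)C | intermediate
5 | 2,2,6-trimethyl-4H-1,3-dioxin-4-one | CC1=CC(=O)OC(C)(C)O1 | starting material
6 | acetyl chloride | CC(=O)Cl | starting material
7 | 1-bromo-3-methylbut-2-ene (prenyl bromide) | CC(C)=CCBr | starting material
8 | 2,2-dimethyl-6-(2-oxopropyl)-4H-1,3-dioxin-4-one (present as its lithium enolate) | CC(=O)CC1=CC(=O)OC(C)(C)O1 | intermediate (not isolated)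
9 | 2,2-dimethyl-6-(6-methyl-2-oxohept-5-en-3-yl)-4H-1,3-dioxin-4-one (racemic) | CC(=O)C(CC=C(C)C)C1=CC(=O)OC(C)(C)O1 | intermediate
10 | 6-[(10S)-10-[3,4-bis(triisopropylsilyloxy)phenyl]-10-hydroxy-2-methyl-6,8-dioxodec-2-en-5-yl]-2,2-dimethyl-4H-1,3-dioxin-4-one | O[C@H](c1ccc(O[Si](C(C)C)(C(C)C)C(C)C)c(O[Si](C(C)C)(C(C)C)C(C)C)c1)CC(=O)CC(=O)C(CC=C(C)C)C1=CC(=O)OC(C)(C)O1 | intermediate
11 | (2S)-2-[3,4-bis(triisopropylsilyloxy)phenyl]-6-[1-(2,2-dimethyl-4-oxo-4H-1,3-dioxin-6-yl)-4-methylpent-3-en-1-yl]-2,3-dihydro-4H-pyran-4-one | O=C1C=C(C(CC=C(C)C)C2=CC(=O)OC(C)(C)O2)O[C@H](c2ccc(O[Si](C(C)C)(C(C)C)C(C)C)c(O[Si](C(C)C)(C(C)C)C(C)C)c2)C1 | intermediate (not isolated)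
12 | 4-[(2S)-2-[3,4-bis(triisopropylsilyloxy)phenyl]-4-oxo-3,4-dihydro-2H-pyran-6-yl]-7-methyl-3-oxoocta-1,6-dien-1-one (acylketene) | O=C1C=C(C(CC=C(C)C)C(=O)C=C=O)O[C@H](c2ccc(O[Si](C(C)C)(C(C)C)C(C)C)c(O[Si](C(C)C)(C(C)C)C(C)C)c2)C1 | intermediate (not isolated)
13 | (2S)-2-[3,4-bis(triisopropylsilyloxy)phenyl]-5,7-dihydroxy-8-(3-methylbut-2-en-1-yl)-2,3-dihydro-4H-chromen-4-one | CC(C)=CCc1c(O)cc(O)c2c1O[C@H](c1ccc(O[Si](C(C)C)(C(C)C)C(C)C)c(O[Si](C(C)C)(C(C)C)C(C)C)c1)CC2=O | intermediate
14 | (2S)-2-[3,4-bis(triisopropylsilyloxy)phenyl]-5,7-dihydroxy-8-[(2E)-4-hydroxy-3-methylbut-2-en-1-yl]-2,3-dihydro-4H-chromen-4-one | C/C(=C\Cc1c(O)cc(O)c2c1O[C@H](c1ccc(O[Si](C(C)C)(C(C)C)C(C)C)c(O[Si](C(C)C)(C(C)C)C(C)C)c1)CC2=O)CO | intermediate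
15 | licoleafol | C/C(=C\Cc1c(O)cc(O)c2c1O[C@H](c1ccc(O)c(O)c1)CC2=O)CO | target

**Totals**
Total step count: 7. Longest linear sequence: 6 steps (1 → 2 → 4 → 10 → 13 → 14 → 15).

**Three steps most likely to fail**

Step 5 (ring A closure of the acylketene). The ketene may dimerise or be hydrolysed before it cyclises, and the carbon nucleophile is only moderately reactive. The fallback sets out from 10 and turns the closure into an ionic one. The cyclodehydration and thermolysis are run in toluene–methanol (PPTS, 60 °C, then 110 °C in a sealed tube), so that the acylketene is captured as methyl 4-[(2S)-2-[3,4-bis(triisopropylsilyloxy)phenyl]-4-oxo-3,4-dihydro-2H-pyran-6-yl]-7-methyl-3-oxooct-6-enoate F1. Ring A is then closed by a Claisen (Dieckmann-type) condensation of the vinylogous enolate onto the ester with Mg(OMe)2 in MeOH at 0 °C, which returns to the route at 13. The ee must be checked there, because base can open ring C reversibly.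

Step 4 (dianion acylation). The dianion may only enolise thioester 4, or the alkoxide may undergo retro-aldol cleavage. The fallback sets out from 2 and 9 and moves the stereo-defining event. Horner–Wadsworth–Emmons reaction of 2 with diethyl [2-(methoxy(methyl)amino)-2-oxoethyl]phosphonate (NaH, THF) gives the non-enolisable acyl donor (2E)-3-[3,4-bis(triisopropylsilyloxy)phenyl]-N-methoxy-N-methylprop-2-enamide F2. The dianion of 9 (LDA, THF, −78 °C) is acylated by it to 6-[(9E)-10-[3,4-bis(triisopropylsilyloxy)phenyl]-2-methyl-6,8-dioxodeca-2,9-dien-5-yl]-2,2-dimethyl-4H-1,3-dioxin-4-one F3. A quinidine- or quinine-derived bifunctional squaramide (10 mol%, toluene, rt; pseudo-enantiomer chosen for S) then catalyses 6-endo oxa-Michael addition of the diketone enol to the enone, which sets C2 and returns to the route at 11; heating that solution completes step 5.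

Step 6 (SeO2 on a free 5,7-dihydroxyflavanone). Phenol oxidation, over-oxidation to the enal or dehydrogenation to the flavone are possible. The fallback sets out from 13. Cross-metathesis with methacrolein (Hoveyda–Grubbs II, 5 mol%, CH2Cl2, 40 °C) exchanges the isopropylidene terminus for the thermodynamically favoured E enal (2S)-2-[3,4-bis(triisopropylsilyloxy)phenyl]-5,7-dihydroxy-8-[(2E)-3-methyl-4-oxobut-2-en-1-yl]-2,3-dihydro-4H-chromen-4-one F4. NaBH(OAc)3 (THF/AcOH, rt) reduces the aldehyde but not the hydrogen-bonded aryl ketone, which returns to the route at 14.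

**Further compounds**
F1 | step 5 | methyl 4-[(2S)-2-[3,4-bis(triisopropylsilyloxy)phenyl]-4-oxo-3,4-dihydro-2H-pyran-6-yl]-7-methyl-3-oxooct-6-enoate | O=C1C=C(C(CC=C(C)C)C(=O)CC(=O)OC)O[C@H](c2ccc(O[Si](C(C)C)(C(C)C)C(C)C)c(O[Si](C(C)C)(C(C)C)C(C)C)c2)C1
F2 | step 4 | (2E)-3-[3,4-bis(triisopropylsilyloxy)phenyl]-N-methoxy-N-methylprop-2-enamide | CON(C)C(=O)/C=C/c1ccc(O[Si](C(C)C)(C(C)C)C(C)C)c(O[Si](C(C)C)(C(C)C)C(C)C)c1
F3 | step 4 | 6-[(9E)-10-[3,4-bis(triisopropylsilyloxy)phenyl]-2-methyl-6,8-dioxodeca-2,9-dien-5-yl]-2,2-dimethyl-4H-1,3-dioxin-4-one | CC(C)=CCC(C(=O)CC(=O)/C=C/c1ccc(O[Si](C(C)C)(C(C)C)C(C)C)c(O[Si](C(C)C)(C(C)C)C(C)C)c1)C1=CC(=O)OC(C)(C)O1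
F4 | step 6 | (2S)-2-[3,4-bis(triisopropylsilyloxy)phenyl]-5,7-dihydroxy-8-[(2E)-3-methyl-4-oxobut-2-en-1-yl]-2,3-dihydro-4H-chromen-4-one | C/C(=C\Cc1c(O)cc(O)c2c1O[C@H](c1ccc(O[Si](C(C)C)(C(C)C)C(C)C)c(O[Si](C(C)C)(C(C)C)C(C)C)c1)CC2=O)C=O
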